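## Retrosynthetic overview

1. Target 20 ⇐ acetonide 19 by acetal hydrolysis.
2. 19 ⇐ acyclic (Z,Z)-epoxy-triene 18 by one oxidosqualene-type cationic cascade: ring A first (C4–C5 bond), then ring B (C9–C10 bond), ending with proton loss from C17. The two Z-alkenes are chosen so that the anti additions give the cis ring fusion and put C11 cis to CH3-20.
3. 18 ⇐ triene 15 + 3-bromobutenolide 16 by hydroboration and B-alkyl Suzuki coupling (C12–C13).
4. 15 ⇐ (Z)-vinyl iodide 7 (from neryl acetate: ozonolysis, iodo-Wittig, C11 extended to a diene) + epoxy iodide 13 (dioxanone Wittig, Shi epoxidation) by Negishi coupling (C1–C10).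

Assumption: the SMILES is read literally, so 3-OH, H-5, CH3-20 and the C9 side chain all lie on one face (cis-fused decalin; 3R,5R,9R,10S in labdane numbering, which is used below), and C4 is not a stereocentre.

## Route

Step 1
Reactants: 1 neryl acetate
Product: 3 (2Z)-3-methyl-6-oxohex-2-en-1-yl acetate, via secondary ozonide 2 (not isolated)
Conditions: O3 (1.0 equiv), CH2Cl2, −78 °C; then Me2S, −78 °C → rt
Reagents that add atoms: ozone, O=[O+][O-]
Why: Criegee ozonolysis cleaves only the electron-rich trisubstituted 6,7-alkene because the 2,3-alkene is deactivated by the allylic acetate, and the Z-alkene (later C8=C9) is untouched.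

Step 2
Reactants: 3 (2Z)-3-methyl-6-oxohex-2-en-1-yl acetate
Product: 4 (2Z,6Z)-7-iodo-3-methylocta-2,6-dien-1-yl acetate
Conditions: Ph3PEt+ I−, n-BuLi, THF, rt; I2, −78 °C; NaN(SiMe3)2, −20 °C; then 3, −78 → −20 °C
Reagents that add atoms: ethyltriphenylphosphonium iodide, CC[P+](c1ccccc1)(c1ccccc1)c1ccccc1.[I-]; iodine, II
Why: Wittig olefination with the α-iodoethylidene ylide (Stork–Zhao-type iodo-olefination) gives the 2-iodoalk-2-ene with iodine cis to the chain (Z), which fixes the later C5=C10 geometry.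

Step 3
Reactants: 4 (2Z,6Z)-7-iodo-3-methylocta-2,6-dien-1-yl acetate
Product: 5 (2Z,6Z)-7-iodo-3-methylocta-2,6-dien-1-ol
Conditions: K2CO3 (cat.), MeOH, 0 °C → rt
Reagents that add atoms: none
Why: Base-catalysed transesterification removes the acetate without affecting the vinyl iodide or either alkene geometry.

Step 4
Reactants: 5 (2Z,6Z)-7-iodo-3-methylocta-2,6-dien-1-ol
Product: 6 (2Z,6Z)-7-iodo-3-methylocta-2,6-dienal
Conditions: PhI(OAc)2 (1.1 equiv), TEMPO (10 mol %), CH2Cl2, rt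
Reagents that add atoms: none
Why: The TEMPO/PhI(OAc)2 oxidation of an allylic alcohol is neutral and gives the neral-type Z-enal without Z/E isomerisation.

Step 5
Reactants: 6 (2Z,6Z)-7-iodo-3-methylocta-2,6-dienal
Product: 7 (3Z,7Z)-8-iodo-4-methylnona-1,3,7-triene
Conditions: Ph3PMe+ Br−, KN(SiMe3)2, THF, 0 °C; then 6, −78 → 0 °C
Reagents that add atoms: methyltriphenylphosphonium bromide, C[P+](c1ccccc1)(c1ccccc1)c1ccccc1.[Br-]
Why: Wittig methylenation of the enal (as for neral) gives the terminal 1,3-diene that supplies C12 and leaves both Z-alkenes unchanged.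

Step 6
Reactants: 8 (3-hydroxypropyl)triphenylphosphonium bromide; 9 2,2-dimethyl-1,3-dioxan-5-one
Product: 11 3-(2,2-dimethyl-1,3-dioxan-5-ylidene)propan-1-ol, via oxido ylide 10 (not isolated)
Conditions: n-BuLi (2.0 equiv), THF, −78 → 0 °C; then 9, −78 °C → rt
Reagents that add atoms: none
Why: Wittig olefination of the symmetric ketone with the γ-oxido ylide gives the trisubstituted alkene with no geometry issue and already carries C18 and C19 as a protected pair.

Step 7
Reactants: 11 3-(2,2-dimethyl-1,3-dioxan-5-ylidene)propan-1-ol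
Product: 12 2-[(2R)-6,6-dimethyl-1,5,7-trioxaspiro[2.5]octan-2-yl]ethan-1-ol
Conditions: D-fructose-derived Shi ketone (30 mol %), KHSO5 (as 2KHSO5·KHSO4·K2SO4), K2CO3, Bu4NHSO4 (cat.), MeCN/CH2(OMe)2/aq. Na2B4O7 buffer (pH 10.5), 0 °C
Reagents that add atoms: potassium peroxymonosulfate, [K+].[O-]S(=O)(=O)OO
Why: Shi asymmetric epoxidation of the only alkene present delivers oxygen through the spiro transition state of the D-fructose ketone to give the (R)-epoxide, which is the future C3 stereocentre.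

Step 8
Reactants: 12 2-[(2R)-6,6-dimethyl-1,5,7-trioxaspiro[2.5]octan-2-yl]ethan-1-ol
Product: 13 (2R)-2-(2-iodoethyl)-6,6-dimethyl-1,5,7-trioxaspiro[2.5]octane
Conditions: I2, PPh3, imidazole, CH2Cl2, 0 °C
Reagents that add atoms: iodine, II
Why: Appel-type iodination of the primary alcohol is fast at 0 °C under imidazole buffering and does not touch the trisubstituted epoxide or C3.

Step 9
Reactants: 13 (2R)-2-(2-iodoethyl)-6,6-dimethyl-1,5,7-trioxaspiro[2.5]octane; 7 (3Z,7Z)-8-iodo-4-methylnona-1,3,7-triene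
Product: 15 (2R)-2-[(3Z,7Z)-3,7-dimethyldeca-3,7,9-trien-1-yl]-6,6-dimethyl-1,5,7-trioxaspiro[2.5]octane, via alkylzinc iodide 14 (not isolated)
Conditions: Zn dust, LiCl, THF, 35 °C; then 7, PdCl2(dppf) (5 mol %), THF, 40 °C
Reagents that add atoms: none
Why: Zinc inserts into the primary C–I bond without opening the epoxide, and the Negishi coupling replaces the vinyl iodine with retention, so C1 ends cis to C6 (Z at C5=C10).

Step 10
Reactants: 15 (2R)-2-[(3Z,7Z)-3,7-dimethyldeca-3,7,9-trien-1-yl]-6,6-dimethyl-1,5,7-trioxaspiro[2.5]octane; 16 3-bromofuran-2(5H)-one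
Product: 18 3-{(3Z,7Z)-10-[(2R)-6,6-dimethyl-1,5,7-trioxaspiro[2.5]octan-2-yl]-4,8-dimethyldeca-3,7-dien-1-yl}furan-2(5H)-one, via B-alkyl-9-BBN borane 17 (not isolated)
Conditions: 9-BBN dimer, THF, 0 °C → rt; then 16, PdCl2(dppf) (5 mol %), AsPh3, K3PO4 (aq), DMF, rt
Reagents that add atoms: none
Why: 9-BBN adds only to the monosubstituted end of the 1,3-diene (boron on C12, as in the homogeranyl case), and the B-alkyl Suzuki–Miyaura coupling with the α-bromobutenolide forms C12–C13 without moving any double bond.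

Step 11
Reactants: 18 3-{(3Z,7Z)-10-[(2R)-6,6-dimethyl-1,5,7-trioxaspiro[2.5]octan-2-yl]-4,8-dimethyldeca-3,7-dien-1-yl}furan-2(5H)-one
Product: 19 3-{2-[(1'R,4a'R,6'R,8a'S)-6'-hydroxy-2,2,8a'-trimethyl-2'-methylideneoctahydro-1'H-spiro[1,3-dioxane-5,5'-naphthalen]-1'-yl]ethyl}furan-2(5H)-one
Conditions: MeAlCl2 (3 equiv), CH2Cl2, −78 °C; Et3N/MeOH quench, aq. NaHCO3; AgNO3-impregnated silica to remove endocyclic alkene isomers
Reagents that add atoms: none
Why: Proposed new method: Lewis-acid opening of the (R)-epoxide at tertiary C4 starts a concerted anti-addition (Stork–Eschenmoser) chair–chair cascade in which the Z-alkene C5=C10 gives the cis ring fusion (H-5 cis to CH3-20), the Z-alkene C8=C9 puts C11 axial and cis to CH3-20, the equatorial C3–O bond from the (R)-epoxide fixes the absolute sense, and the methylaluminium species takes a C17 proton to give the 8(17)-alkene; the closest known reaction type is the Lewis-acid epoxy-polyene cyclization of (E,E)-epoxyfarnesyl and -geranylgeranyl derivatives, which has not been run on a (Z,Z)-triene carrying a bis(alkoxymethyl) epoxide.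

Step 12
Reactants: 19 3-{2-[(1'R,4a'R,6'R,8a'S)-6'-hydroxy-2,2,8a'-trimethyl-2'-methylideneoctahydro-1'H-spiro[1,3-dioxane-5,5'-naphthalen]-1'-yl]ethyl}furan-2(5H)-one
Product: 20 3-{2-[(1R,4aR,6R,8aS)-6-hydroxy-5,5-bis(hydroxymethyl)-8a-methyl-2-methylidenedecahydronaphthalen-1-yl]ethyl}furan-2(5H)-one
Conditions: AcOH/THF/H2O (3:1:1), 40 °C
Reagents that add atoms: none
Why: Mild acid-catalysed acetal hydrolysis frees the two hydroxymethyl groups without isomerising the exocyclic alkene or opening the butenolide, and no stereocentre is touched.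

## Compound list

1 | neryl acetate, (2Z)-3,7-dimethylocta-2,6-dien-1-yl acetate | CC(=O)OC/C=C(C)\CCC=C(C)C | starting material
2 | (2Z)-5-(5,5-dimethyl-1,2,4-trioxolan-3-yl)-3-methylpent-2-en-1-yl acetate (secondary ozonide) | CC(=O)OC/C=C(C)\CCC1OOC(C)(C)O1 | intermediate (not isolated)
3 | (2Z)-3-methyl-6-oxohex-2-en-1-yl acetate | CC(=O)OC/C=C(C)\CCC=O | intermediate
4 | (2Z,6Z)-7-iodo-3-methylocta-2,6-dien-1-yl acetate | CC(=O)OC/C=C(C)\CC/C=C(C)\I | intermediate
5 | (2Z,6Z)-7-iodo-3-methylocta-2,6-dien-1-ol | OC/C=C(C)\CC/C=C(C)\I | intermediate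
6 | (2Z,6Z)-7-iodo-3-methylocta-2,6-dienal | O=C/C=C(C)\CC/C=C(C)\I | intermediate
7 | (3Z,7Z)-8-iodo-4-methylnona-1,3,7-triene | C=C/C=C(C)\CC/C=C(C)\I | intermediate
8 | (3-hydroxypropyl)triphenylphosphonium bromide | OCCC[P+](c1ccccc1)(c1ccccc1)c1ccccc1.[Br-] | starting material
9 | 2,2-dimethyl-1,3-dioxan-5-one | CC1(C)OCC(=O)CO1 | starting material
10 | lithium 3-(triphenyl-λ5-phosphanylidene)propan-1-olate (oxido ylide) | [Li+].[O-]CCC=P(c1ccccc1)(c1ccccc1)c1ccccc1 | intermediate (not isolated)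
11 | 3-(2,2-dimethyl-1,3-dioxan-5-ylidene)propan-1-ol | OCCC=C1COC(C)(C)OC1 | intermediate
12 | 2-[(2R)-6,6-dimethyl-1,5,7-trioxaspiro[2.5]octan-2-yl]ethan-1-ol | OCC[C@H]1OC12COC(C)(C)OC2 | intermediate
13 | (2R)-2-(2-iodoethyl)-6,6-dimethyl-1,5,7-trioxaspiro[2.5]octane | ICC[C@H]1OC12COC(C)(C)OC2 | intermediate
14 | iodo{2-[(2R)-6,6-dimethyl-1,5,7-trioxaspiro[2.5]octan-2-yl]ethyl}zinc | I[Zn]CC[C@H]1OC12COC(C)(C)OC2 | intermediate (not isolated)
15 | (2R)-2-[(3Z,7Z)-3,7-dimethyldeca-3,7,9-trien-1-yl]-6,6-dimethyl-1,5,7-trioxaspiro[2.5]octane | C=C/C=C(C)\CC/C=C(C)\CC[C@H]1OC12COC(C)(C)OC2 | intermediate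
16 | 3-bromofuran-2(5H)-one | O=C1OCC=C1Br | starting material
17 | 9-{(3Z,7Z)-10-[(2R)-6,6-dimethyl-1,5,7-trioxaspiro[2.5]octan-2-yl]-4,8-dimethyldeca-3,7-dien-1-yl}-9-borabicyclo[3.3.1]nonane | B1(CC/C=C(C)\CC/C=C(C)\CC[C@H]3OC34COC(C)(C)OC4)C2CCCC1CCC2 | intermediate (not isolated)
18 | 3-{(3Z,7Z)-10-[(2R)-6,6-dimethyl-1,5,7-trioxaspiro[2.5]octan-2-yl]-4,8-dimethyldeca-3,7-dien-1-yl}furan-2(5H)-one | O=C1OCC=C1CC/C=C(C)\CC/C=C(C)\CC[C@H]2OC23COC(C)(C)OC3 | intermediate
19 | 3-{2-[(1'R,4a'R,6'R,8a'S)-6'-hydroxy-2,2,8a'-trimethyl-2'-methylideneoctahydro-1'H-spiro[1,3-dioxane-5,5'-naphthalen]-1'-yl]ethyl}furan-2(5H)-one (target with C18/C19 tied as the acetonide; cis-fused) | C=C1CC[C@H]2C3(COC(C)(C)OC3)[C@H](O)CC[C@@]2(C)[C@@H]1CCC1=CCOC1=O | intermediate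
20 | 3-{2-[(1R,4aR,6R,8aS)-6-hydroxy-5,5-bis(hydroxymethyl)-8a-methyl-2-methylidenedecahydronaphthalen-1-yl]ethyl}furan-2(5H)-one | C=C1CC[C@H]2C(CO)(CO)[C@H](O)CC[C@@]2(C)[C@@H]1CCC1=CCOC1=O | target

## Step count and risks

Total steps: 12. Longest linear sequence: 9 steps (steps 1–5 and 9–12, from neryl acetate); steps 6–8 are the side branch.

The three steps most likely to fail:

Step 11 (cascade). The doubly oxygenated epoxide may ionise poorly or rearrange, the acetonide may not survive the Lewis acid, and proton loss may give mainly endocyclic alkenes. The fallback changes the termination and sets out from 18. The same cationic cascade is run with a hydrated Lewis acid (FeCl3·6H2O, CH2Cl2, 0 °C) so that water captures the C8 cation, giving the C8 tertiary alcohol F1. Its C3 hydroxyl is silylated (Et3SiCl, imidazole) to give the 3-O-triethylsilyl ether F2. The tertiary alcohol is then dehydrated with the Burgess reagent; in this syn elimination the methyl hydrogens reach the required geometry most easily, which should favour the exocyclic 3-O-triethylsilyl ether of 19 F3. Aqueous AcOH (or HF·pyridine) removes the silyl ether and the acetonide together, and the route is rejoined at 20.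

Step 9 (Negishi coupling). The epoxide-bearing alkylzinc may form sluggishly or open. The fallback reverses the polarity and sets out from 7. Iodine–lithium exchange (t-BuLi, 2 equiv, Et2O, −78 °C, faster than addition to the diene) gives [(2E,6Z)-6-methylnona-2,6,8-trien-2-yl]lithium F4 with retention of geometry. ZnCl2 converts it into chlorido[(2Z,6Z)-6-methylnona-2,6,8-trien-2-yl]zinc F5. F5 is coupled with the unactivated primary iodide 13 (Pd2(dba)3, P(c-C5H9)3, N-methylimidazole, THF/NMP, 80 °C), and the route is rejoined at 15.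

Step 10 (B-alkyl Suzuki coupling). The base-sensitive bromobutenolide may decompose under aqueous base, or the borane may protodeborylate. The fallback builds the butenolide by enolate chemistry and sets out from 15. It is hydroborated as before to 17, and I2/NaOMe converts the borane into (2R)-2-[(3Z,7Z)-10-iodo-3,7-dimethyldeca-3,7-dien-1-yl]-6,6-dimethyl-1,5,7-trioxaspiro[2.5]octane F6. Separately, 3-bromooxolan-2-one and thiophenol (Et3N) give 3-(phenylsulfanyl)oxolan-2-one F7. Its lithium enolate (LiN(i-Pr)2, THF, −78 °C) is alkylated with F6 to give the 3-alkyl-3-(phenylsulfanyl)oxolan-2-one F8. NaIO4 oxidises this to the sulfoxide F9, and thermal syn elimination (toluene, 110 °C, CaCO3) should favour the endocyclic butenolide, rejoining the route at 18.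

Further compounds
F1 | step 11 | C8 tertiary alcohol (water adduct of 19 across C8=C17, either C8 epimer) | CC1(O)CC[C@H]2C3(COC(C)(C)OC3)[C@H](O)CC[C@@]2(C)[C@@H]1CCC1=CCOC1=O
F2 | step 11 | 3-O-triethylsilyl ether of F1 | CC1(O)CC[C@H]2C3(COC(C)(C)OC3)[C@H](O[Si](CC)(CC)CC)CC[C@@]2(C)[C@@H]1CCC1=CCOC1=O
F3 | step 11 | 3-O-triethylsilyl ether of 19 | C=C1CC[C@H]2C3(COC(C)(C)OC3)[C@H](O[Si](CC)(CC)CC)CC[C@@]2(C)[C@@H]1CCC1=CCOC1=O
F4 | step 9 | [(2E,6Z)-6-methylnona-2,6,8-trien-2-yl]lithium | C=C/C=C(C)\CC/C=C(C)\[Li]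
F5 | step 9 | chlorido[(2Z,6Z)-6-methylnona-2,6,8-trien-2-yl]zinc | C=C/C=C(C)\CC/C=C(C)\[Zn]Cl
F6 | step 10 | (2R)-2-[(3Z,7Z)-10-iodo-3,7-dimethyldeca-3,7-dien-1-yl]-6,6-dimethyl-1,5,7-trioxaspiro[2.5]octane | ICC/C=C(C)\CC/C=C(C)\CC[C@H]1OC12COC(C)(C)OC2
F7 | step 10 | 3-(phenylsulfanyl)oxolan-2-one | O=C1OCCC1Sc1ccccc1
F8 | step 10 | 3-{(3Z,7Z)-10-[(2R)-6,6-dimethyl-1,5,7-trioxaspiro[2.5]octan-2-yl]-4,8-dimethyldeca-3,7-dien-1-yl}-3-(phenylsulfanyl)oxolan-2-one | O=C1OCCC1(Sc1ccccc1)CC/C=C(C)\CC/C=C(C)\CC[C@H]2OC23COC(C)(C)OC3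
F9 | step 10 | 3-{(3Z,7Z)-10-[(2R)-6,6-dimethyl-1,5,7-trioxaspiro[2.5]octan-2-yl]-4,8-dimethyldeca-3,7-dien-1-yl}-3-(phenylsulfinyl)oxolan-2-one | O=C1OCCC1(S(=O)c1ccccc1)CC/C=C(C)\CC/C=C(C)\CC[C@H]2OC23COC(C)(C)OC3
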